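**Retrosynthetic overview**

1. Locants: rings A (terminal pyrrole), B (methoxy-2H-pyrrole) and C (ansa pyrrole); C-1' to C-7' are the seven CH2 groups of the ansa chain counted from ring C, C-8' is the tetrahydropyran CH that carries the chain, C-9' the ring CH2, C-10' the CH(CH3)O carbon; the "meso carbon" is the CH bonded to ring C, C-8' and the spiro carbon.
2. Last disconnection (tetrahydropyran, spiro centre, rings A/B): the spiro C–O and meso C–ring B bonds are cut to a [9](2,5)pyrrolophane ketone (meso carbon as 2-acylpyrrole C=O, C-10' OH free) and 4-methoxy-2,2'-bipyrrole; one acid cascade sets the meso and spiro centres from C-8' and C-10'.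
3. Key disconnection (12-membered ansa ring) at C-6'–C-7': with the meso carbon at the ketone level, C-7' is the β-carbon of a 2-acylpyrrole, a homoenolate position. It is stored in a cyclopropanol whose three ring atoms are the meso carbon, C-8' and C-7', and is joined to a C-6' iodide (two natively electrophilic carbons united by polarity reversal); the same event closes the ansa ring, erases the temporary ring and unveils the ketone, with C-8' untouched.
4. The cyclopropanol comes from a Kulinkovich reaction between a ring C pyrrole-2-carboxylate carrying C-1'–C-6' and (S)-pent-4-en-2-ol, which brings C-7'–C-11' and the only purchased stereocentre (C-10'); C-8' is relayed from it.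
5. Ring order: ring C (purchased) → cyclopropane (temporary) → ansa ring → rings A/B (bipyrrole, made separately) → tetrahydropyran with the spiro fusion.

Key step: step 5

Remark on the chemistry: the target is read as spiro C (R), C-10' (S), C-8' (S), meso C (S); methyl 5-bromo-1H-pyrrole-2-carboxylate, 6-chlorohex-1-ene, (S)-pent-4-en-2-ol, 4-methoxy-1,5-dihydro-2H-pyrrol-2-one and pyrrole are taken as purchasable.

**Route**

Step 1
Reactants: 1 methyl 5-bromo-1H-pyrrole-2-carboxylate
Product: 2 methyl 5-bromo-1-{[2-(trimethylsilyl)ethoxy]methyl}-1H-pyrrole-2-carboxylate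
Conditions: NaH, SEMCl, DMF, 0 °C to rt
Reagents that add atoms: 2-(trimethylsilyl)ethoxymethyl chloride (SEMCl), C[Si](C)(C)CCOCCl
Why: N-alkylation (SN2) of the sodium pyrrolide masks the acidic N–H, which would otherwise quench the Grignard reagent and deactivate the ester in step 3, with a group that cannot migrate to the later cyclopropanol oxygen; no stereocentre.

Step 2
Reactants: 2 methyl 5-bromo-1-{[2-(trimethylsilyl)ethoxy]methyl}-1H-pyrrole-2-carboxylate; 3 6-chlorohex-1-ene
Product: 5 methyl 5-(6-chlorohexyl)-1-{[2-(trimethylsilyl)ethoxy]methyl}-1H-pyrrole-2-carboxylate, via alkylborane 4 (not isolated)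
Conditions: 3, 9-BBN-H, THF, 0 °C to rt; then 2, PdCl2(dppf) (5 mol %), aq. K3PO4, DMF, 60 °C
Reagents that add atoms: none
Why: Anti-Markovnikov hydroboration of the terminal alkene followed by B-alkyl Suzuki–Miyaura coupling with the electron-poor 2-bromopyrrole installs C-1' to C-6', the primary chloride being inert in both stages; no stereocentre.

Step 3
Reactants: 5 methyl 5-(6-chlorohexyl)-1-{[2-(trimethylsilyl)ethoxy]methyl}-1H-pyrrole-2-carboxylate; 6 (S)-pent-4-en-2-ol
Product: 7 (1S,2R)-1-[5-(6-chlorohexyl)-1-{[2-(trimethylsilyl)ethoxy]methyl}-1H-pyrrol-2-yl]-2-[(2S)-2-hydroxypropyl]cyclopropan-1-ol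
Conditions: ClTi(OiPr)3, c-C5H9MgCl (slow addition), THF, rt; aq. NH4Cl
Reagents that add atoms: none
Why: Kulinkovich hydroxycyclopropanation in its ligand-exchange, homoallylic-alkoxide-directed form: the titanium alkoxide of 6 binds its own alkene as a titanacyclopropane that adds twice to the ester carbonyl, the tether placing the pyrrolyl group trans to the hydroxypropyl arm, and C-8' (cyclopropane C-2) should be set by 1,3-induction from C-10', whose methyl group is expected to take the exo face of the bicyclic oxatitanacycle, while cyclopropane C-1 is a sacrificial centre.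

Step 4
Reactants: 7 (1S,2R)-1-[5-(6-chlorohexyl)-1-{[2-(trimethylsilyl)ethoxy]methyl}-1H-pyrrol-2-yl]-2-[(2S)-2-hydroxypropyl]cyclopropan-1-ol
Product: 8 (1S,2R)-2-[(2S)-2-hydroxypropyl]-1-[5-(6-iodohexyl)-1-{[2-(trimethylsilyl)ethoxy]methyl}-1H-pyrrol-2-yl]cyclopropan-1-ol
Conditions: NaI, NaHCO3 (cat.), butan-2-one, 70 °C
Reagents that add atoms: sodium iodide, [Na+].[I-]
Why: Finkelstein exchange (SN2, driven by precipitation of NaCl) turns the chloride that survived the organometallic steps into the iodide needed for halogen-atom abstraction, the buffered neutral medium sparing the acid- and base-sensitive cyclopropanol; no stereocentre is touched.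

Step 5
Reactants: 8 (1S,2R)-2-[(2S)-2-hydroxypropyl]-1-[5-(6-iodohexyl)-1-{[2-(trimethylsilyl)ethoxy]methyl}-1H-pyrrol-2-yl]cyclopropan-1-ol
Product: 9 (3S)-3-[(2S)-2-hydroxypropyl]-14-{[2-(trimethylsilyl)ethoxy]methyl}-14-azabicyclo[9.2.1]tetradeca-1(13),11-dien-2-one (N-SEM ketopyrrolophane)
Conditions: NiCl2(dme) (10 mol %), 4,4'-di-tert-butyl-2,2'-bipyridine (12 mol %), Zn (20 mol %), K3PO4 (2 equiv), DMA/THF, 0.002 M (slow addition of 8), 35 °C
Reagents that add atoms: none
Why: Proposed new method: exchange of the cyclopropanol O–H onto divalent nickel and strain-driven β-carbon elimination at the less substituted ring bond (meso carbon–C-7') should give a ketone-chelated nickel homoenolate, while a monovalent nickel species abstracts the iodine atom at C-6'; capture of the resulting primary radical at the homoenolate nickel centre and C(sp3)–C(sp3) reductive elimination from trivalent nickel then forge C-6'–C-7' and return monovalent nickel, the whole being redox-neutral with K3PO4 taking up HI. The closest known reaction types are the intermolecular nickel-catalysed β-alkylation of cyclopropanol-derived homoenolates with alkyl radical precursors and the nickel-catalysed alkyl–alkyl Negishi coupling of primary iodides; only the ring-closing mode is new. The single ring closed is the 12-membered ansa ring, formed not by direct radical attack on carbon but by radical capture at nickel (13-membered nickelacycle) followed by ring-contracting reductive elimination, and the cyclopropane is opened in the same event. No stereocentre is created: C-8' is a spectator of the bond that breaks and is carried through with its configuration, whereas the sacrificial cyclopropanol carbon becomes the planar acylpyrrole carbonyl. The step needs regioselective cleavage of the CH2–C(OH) bond (secured by the substituent on C-8', which shields the other ring bond), no β-hydride elimination to the enone (secured by the five-membered O–Ni chelate, in which the C-8' hydrogen cannot become syn-coplanar with nickel) and ring closure in preference to oligomerisation or O-alkylation (secured by high dilution, the mild insoluble base and fast iodine abstraction); the free C-10' hydroxyl has no strain-driven pathway and should be a spectator.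

Step 6
Reactants: 9 (3S)-3-[(2S)-2-hydroxypropyl]-14-{[2-(trimethylsilyl)ethoxy]methyl}-14-azabicyclo[9.2.1]tetradeca-1(13),11-dien-2-one
Product: 10 (3S)-3-[(2S)-2-hydroxypropyl]-14-azabicyclo[9.2.1]tetradeca-1(13),11-dien-2-one (ketopyrrolophane)
Conditions: Bu4NF, THF, 60 °C; H2O
Reagents that add atoms: none
Why: Fluoride attack at silicon fragments the SEM group (loss of ethene and formaldehyde), the 2-acyl group making the pyrrolide a good leaving group, and the brief exposure to a weakly basic medium should leave the C-8' centre α to the ketone intact.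

Step 7
Reactants: 11 4-methoxy-1,5-dihydro-2H-pyrrol-2-one; 12 pyrrole
Product: 13 4-methoxy-1H,1'H-2,2'-bipyrrole
Conditions: POCl3, CH2Cl2, 0 °C; then 12 (excess), rt; aq. NaOH
Reagents that add atoms: none
Why: Vilsmeier–Haack-type heteroarylation of a lactam: POCl3 converts the vinylogous carbamate into a chloroiminium ion that pyrrole attacks at its C-2, and the resulting 2H-pyrrole tautomerises to the aromatic bipyrrole, whose free α-position next to the methoxy group is the nucleophile of step 8; no stereocentre.

Step 8
Reactants: 10 (3S)-3-[(2S)-2-hydroxypropyl]-14-azabicyclo[9.2.1]tetradeca-1(13),11-dien-2-one; 13 4-methoxy-1H,1'H-2,2'-bipyrrole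
Product: 15 premarineosin A, via hydroxy prodiginine 14 (not isolated)
Conditions: HCl (2 equiv, in MeOH), CH2Cl2/MeOH, 0 °C to rt; aq. NaHCO3
Reagents that add atoms: none
Why: Acid-promoted condensation of a 2-acylpyrrole with an α-free pyrrole (dipyrrin/prodiginine synthesis) followed by biomimetic spiroaminal formation: the γ-hydroxy ketone ionises through its cyclic hemiketal to a pyrrole-stabilised oxocarbenium (azafulvenium) ion that C-5 of 13 captures, loss of water gives the ansa-strained prodiginine 14, and its twisted chromophore is protonated at the meso carbon and trapped at ring B C-2 by the C-10' hydroxyl in a reversible six-membered N,O-ketalisation, so that the meso and spiro centres are set together under thermodynamic substrate control from C-8' and C-10', expected to favour the isomer with ring C and the C-7' methylene trans on the tetrahydropyran and the ring B nitrogen cis to ring C.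

**Compound list**

1 | methyl 5-bromo-1H-pyrrole-2-carboxylate | COC(=O)c1ccc(Br)[nH]1 | starting material
2 | methyl 5-bromo-1-{[2-(trimethylsilyl)ethoxy]methyl}-1H-pyrrole-2-carboxylate | COC(=O)c1ccc(Br)n1COCC[Si](C)(C)C | intermediate
3 | 6-chlorohex-1-ene | C=CCCCCCl | starting material
4 | 9-(6-chlorohexyl)-9-borabicyclo[3.3.1]nonane (alkylborane) | ClCCCCCCB1C2CCCC1CCC2 | intermediate
5 | methyl 5-(6-chlorohexyl)-1-{[2-(trimethylsilyl)ethoxy]methyl}-1H-pyrrole-2-carboxylate | COC(=O)c1ccc(CCCCCCCl)n1COCC[Si](C)(C)C | intermediate
6 | (S)-pent-4-en-2-ol | C[C@H](O)CC=C | starting material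
7 | (1S,2R)-1-[5-(6-chlorohexyl)-1-{[2-(trimethylsilyl)ethoxy]methyl}-1H-pyrrol-2-yl]-2-[(2S)-2-hydroxypropyl]cyclopropan-1-ol | C[C@H](O)C[C@@H]1C[C@@]1(O)c2ccc(CCCCCCCl)n2COCC[Si](C)(C)C | intermediate
8 | (1S,2R)-2-[(2S)-2-hydroxypropyl]-1-[5-(6-iodohexyl)-1-{[2-(trimethylsilyl)ethoxy]methyl}-1H-pyrrol-2-yl]cyclopropan-1-ol | C[C@H](O)C[C@@H]1C[C@@]1(O)c2ccc(CCCCCCI)n2COCC[Si](C)(C)C | intermediate
9 | (3S)-3-[(2S)-2-hydroxypropyl]-14-{[2-(trimethylsilyl)ethoxy]methyl}-14-azabicyclo[9.2.1]tetradeca-1(13),11-dien-2-one (N-SEM ketopyrrolophane) | C[C@H](O)C[C@@H]1CCCCCCCc2ccc(C1=O)n2COCC[Si](C)(C)C | intermediate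
10 | (3S)-3-[(2S)-2-hydroxypropyl]-14-azabicyclo[9.2.1]tetradeca-1(13),11-dien-2-one (ketopyrrolophane) | C[C@H](O)C[C@@H]1CCCCCCCc2ccc([nH]2)C1=O | intermediate
11 | 4-methoxy-1,5-dihydro-2H-pyrrol-2-one | COC1=CC(=O)NC1 | starting material
12 | pyrrole | c1cc[nH]c1 | starting material
13 | 4-methoxy-1H,1'H-2,2'-bipyrrole | COc1c[nH]c(-c2ccc[nH]2)c1 | intermediate
14 | ansa-bridged hydroxy prodiginine (azafulvene form: meso carbon doubly bonded to ring B C-2, C-10' OH free, alkene geometry not fixed) | COC1=CC(c2ccc[nH]2)=NC1=C3c4ccc([nH]4)CCCCCCC[C@H]3C[C@H](C)O | intermediate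
15 | premarineosin A | COC1=CC(c2ccc[nH]2)=N[C@]12O[C@@H](C)C[C@@H]1CCCCCCCc3ccc([nH]3)[C@H]12 | target

**Step count and risks**

Total step count: 8. Longest linear sequence: 7 steps (steps 1–6 and 8; step 7 is a one-step side branch).

Steps most likely to fail:

1. Step 5 (Proposed new method). Closure of the strained ansa ring may be slower than protodemetalation of the nickel homoenolate (giving the ring-opened α-methyl ketone), β-hydride elimination, O-alkylation of the cyclopropoxide or intermolecular coupling. The fallback sets out from 7 and comes back at 9, forms the same C-6'–C-7' bond and uses only known reaction types. Oxidative ring opening of the cyclopropanol (Pd(OAc)2 cat., O2, DMSO, rt, where the unstrained secondary alcohol should not be oxidised) would give the α-methylene ketone (4S)-1-[5-(6-chlorohexyl)-1-{[2-(trimethylsilyl)ethoxy]methyl}-1H-pyrrol-2-yl]-4-hydroxy-2-methylidenepentan-1-one F1. Finkelstein exchange (NaI, butan-2-one) would give the iodo enone F2. Slow addition of Bu3SnH/AIBN in benzene at 80 °C and 0.002 M would then close the ring by a 12-endo Giese-type radical macrocyclisation of the iodoalkyl enone. Hydrogen-atom transfer to the α-keto radical is not expected to be selective, so 9 would have to be separated from its C-8' epimer F3, which could be re-equilibrated with DBU and recycled.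

2. Step 3. The titanacyclopropane may add sluggishly to the electron-rich heteroaryl ester, and alkene complexation may show poor facial selectivity (weak 1,3-induction from C-10' to C-8'). The fallback sets out from 5 and comes back at 7, making the cyclopropanation intramolecular. Saponification (LiOH, THF/H2O) would give 5-(6-chlorohexyl)-1-{[2-(trimethylsilyl)ethoxy]methyl}-1H-pyrrole-2-carboxylic acid F4. Esterification with 6 (DCC, DMAP, retention at C-10') would give the homoallyl ester (2S)-pent-4-en-2-yl 5-(6-chlorohexyl)-1-{[2-(trimethylsilyl)ethoxy]methyl}-1H-pyrrole-2-carboxylate F5. Treatment with Ti(OiPr)4 and i-PrMgCl (Et2O, −45 °C to rt) should then trigger the known tandem intramolecular nucleophilic acyl substitution/carbonyl addition of homoallyl esters, in which C-8' is fixed in a five-membered ring that already contains C-10', and deliver 7.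

3. Step 8. Condensation at the hindered, vinylogous-amide-like ketone may stall; the C-8' centre may erode by reversible proton loss from the azafulvenium intermediates during long acid exposure; the five-membered ketal (oxygen on the meso carbon) or the wrong meso/spiro epimer may accumulate. The fallback sets out from 13 and 9 and comes back at 15, replacing the acid condensation by a kinetically controlled organometallic addition. Boc2O/DMAP would convert 13 into di-tert-butyl 4-methoxy-1H,1'H-[2,2'-bipyrrole]-1,1'-dicarboxylate F6. Deprotonation at C-5 of the methoxy ring (between N-Boc and OMe) with lithium 2,2,6,6-tetramethylpiperidide at −78 °C, transmetalation with CeCl3 and addition to 9 (its hydroxyl first converted into the lithium alkoxide with LiN(SiMe3)2) would give the tertiary carbinol F7. Brief CF3CO2H treatment at 0 °C would remove both Boc groups, ionise the carbinol and spirocyclise to N-SEM premarineosin A F8, and Bu4NF would then release 15.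

Further compounds
F1 | step 5 | (4S)-1-[5-(6-chlorohexyl)-1-{[2-(trimethylsilyl)ethoxy]methyl}-1H-pyrrol-2-yl]-4-hydroxy-2-methylidenepentan-1-one | C[C@H](O)CC(=C)C(=O)c1ccc(CCCCCCCl)n1COCC[Si](C)(C)C
F2 | step 5 | (4S)-4-hydroxy-1-[5-(6-iodohexyl)-1-{[2-(trimethylsilyl)ethoxy]methyl}-1H-pyrrol-2-yl]-2-methylidenepentan-1-one | C[C@H](O)CC(=C)C(=O)c1ccc(CCCCCCI)n1COCC[Si](C)(C)C
F3 | step 5 | (3R)-3-[(2S)-2-hydroxypropyl]-14-{[2-(trimethylsilyl)ethoxy]methyl}-14-azabicyclo[9.2.1]tetradeca-1(13),11-dien-2-one (C-8' epimer of 9) | C[C@H](O)C[C@H]1CCCCCCCc2ccc(C1=O)n2COCC[Si](C)(C)C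
F4 | step 3 | 5-(6-chlorohexyl)-1-{[2-(trimethylsilyl)ethoxy]methyl}-1H-pyrrole-2-carboxylic acid | OC(=O)c1ccc(CCCCCCCl)n1COCC[Si](C)(C)C
F5 | step 3 | (2S)-pent-4-en-2-yl 5-(6-chlorohexyl)-1-{[2-(trimethylsilyl)ethoxy]methyl}-1H-pyrrole-2-carboxylate | C=CC[C@H](C)OC(=O)c1ccc(CCCCCCCl)n1COCC[Si](C)(C)C
F6 | step 8 | di-tert-butyl 4-methoxy-1H,1'H-[2,2'-bipyrrole]-1,1'-dicarboxylate | COc1cn(C(=O)OC(C)(C)C)c(-c2cccn2C(=O)OC(C)(C)C)c1
F7 | step 8 | tertiary carbinol from addition of 5-metalated F6 to the ketone of 9 (carbinol carbon unassigned) | COc1cc(-c2cccn2C(=O)OC(C)(C)C)n(C(=O)OC(C)(C)C)c1C3(O)c4ccc(CCCCCCC[C@H]3C[C@H](C)O)n4COCC[Si](C)(C)C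
F8 | step 8 | N-SEM premarineosin A (SEM on the ring C nitrogen) | COC1=CC(c2ccc[nH]2)=N[C@]12O[C@@H](C)C[C@@H]1CCCCCCCc3ccc(n3COCC[Si](C)(C)C)[C@H]12
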